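**Retrosynthetic overview**
- The acid is released last from its tert-butyl ester by a non-protic, lutidine-buffered silyl triflate cleavage.
- Key step: the C7≡C8 triple bond is not made by sp–sp (Cadiot–Chodkiewicz) coupling but by a Fritsch–Buttenberg–Wiechell 1,2-alkynyl shift of a lithium alkylidene carbenoid generated from a 1,1-dibromoolefin; C7 comes from CBr4.
- The dibromoolefin comes from an ynone (Ramirez olefination), and the ynone from acyl Sonogashira coupling of 16-(furan-2-yl)hexadecanoyl chloride with tert-butyl hex-5-ynoate.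
- 16-(Furan-2-yl)hexadecanoic acid comes from 2-furyllithium and 16-bromohexadecanoic acid.
- Rings: the furan is the only ring; it is bought as furan and carried through intact, so no ring is formed in the route.

Assumption: the target has no stereocentre and no stereogenic double bond, so "single enantiomer" is read as the one achiral structure given.
Assumption: tert-butyl hex-5-ynoate is taken as a purchasable catalogue compound.

**Route**

Step 1
Reactants: 1 furan; 2 16-bromohexadecanoic acid
Product: 4 16-(furan-2-yl)hexadecanoic acid, via 2-furyllithium 3 (not isolated)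
Conditions: 1 (3.0 equiv), n-BuLi (2.4 equiv), THF, −78 → 0 °C; then 2 (1.0 equiv), THF/DMPU, −78 °C → rt; 1 M HCl, 0 °C
Reagents that add atoms: none
Why: α-Lithiation of furan followed by SN2 alkylation of the primary bromide, in which one equivalent of 2-furyllithium removes the acid proton and the resulting lithium carboxylate is inert to the heteroaryllithium at these temperatures, so C–C bond formation occurs only at the CH2Br terminus.

Step 2
Reactants: 4 16-(furan-2-yl)hexadecanoic acid; 5 tert-butyl hex-5-ynoate
Product: 7 tert-butyl 22-(furan-2-yl)-7-oxodocos-5-ynoate, via acid chloride 6 (not isolated)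
Conditions: (COCl)2 (1.3 equiv), DMF (1 mol %), CH2Cl2, 0 °C → rt, concentrate; then 5 (1.2 equiv), PdCl2(PPh3)2 (2 mol %), CuI (4 mol %), Et3N (1.5 equiv), THF, rt
Reagents that add atoms: none
Why: Acyl Sonogashira coupling, in which the copper acetylide of 5 transmetalates to the acylpalladium chloride formed from 6 and reductive elimination gives the ynone under conditions that leave the tert-butyl ester and the furan untouched.

Step 3
Reactants: 7 tert-butyl 22-(furan-2-yl)-7-oxodocos-5-ynoate
Product: 8 tert-butyl 7-(dibromomethylidene)-22-(furan-2-yl)docos-5-ynoate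
Conditions: CBr4 (2 equiv), PPh3 (4 equiv), CH2Cl2, 0 °C, 20 min; then 7, 0 °C → rt
Reagents that add atoms: carbon tetrabromide, BrC(Br)(Br)Br
Why: Ramirez (Corey–Fuchs-type) dibromoolefination, a Wittig reaction of pre-formed Ph3P=CBr2 with the ketone, which is activated by the adjacent alkyne, installing the future C7 as the CBr2 carbon.

Step 4
Reactants: 8 tert-butyl 7-(dibromomethylidene)-22-(furan-2-yl)docos-5-ynoate
Product: 10 tert-butyl 23-(furan-2-yl)tricosa-5,7-diynoate, via lithium carbenoid 9 (not isolated)
Conditions: n-BuLi (1.1 equiv), hexanes, −78 → −20 °C; aq. NH4Cl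
Reagents that add atoms: none
Why: Fritsch–Buttenberg–Wiechell rearrangement, in which fast Br/Li exchange in a non-coordinating solvent (faster at −78 °C than attack on the hindered tert-butyl ester) gives carbenoid 9, which loses LiBr on warming with 1,2-shift of the alkynyl group to form the C7≡C8 bond, and since shift of either substituent leads to the same diyne the constitution is secured and no stereocentre is involved.

Step 5
Reactants: 10 tert-butyl 23-(furan-2-yl)tricosa-5,7-diynoate
Product: 12 23-(furan-2-yl)tricosa-5,7-diynoic acid, via trimethylsilyl ester 11 (not isolated)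
Conditions: TMSOTf (2.0 equiv), 2,6-lutidine (3.0 equiv), CH2Cl2, 0 °C; then H2O (pH 5 buffer), rt
Reagents that add atoms: none
Why: Silyl triflate-mediated tert-butyl ester cleavage, in which O-silylation of the ester triggers loss of the tert-butyl group as 2-methylpropene with 2,6-lutidine taking the proton (so no free strong acid or long-lived tert-butyl cation can attack the 2-alkylfuran), and the labile silyl ester 11 is hydrolysed on aqueous work-up.

**Compound list**

1 | furan | c1ccoc1 | starting material
2 | 16-bromohexadecanoic acid | OC(=O)CCCCCCCCCCCCCCCBr | starting material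
3 | 2-furyllithium | [Li]c1ccco1 | intermediate
4 | 16-(furan-2-yl)hexadecanoic acid | OC(=O)CCCCCCCCCCCCCCCc1ccco1 | intermediate
5 | tert-butyl hex-5-ynoate | C#CCCCC(=O)OC(C)(C)C | starting material
6 | 16-(furan-2-yl)hexadecanoyl chloride | O=C(Cl)CCCCCCCCCCCCCCCc1ccco1 | intermediate
7 | tert-butyl 22-(furan-2-yl)-7-oxodocos-5-ynoate | CC(C)(C)OC(=O)CCCC#CC(=O)CCCCCCCCCCCCCCCc1ccco1 | intermediate
8 | tert-butyl 7-(dibromomethylidene)-22-(furan-2-yl)docos-5-ynoate | CC(C)(C)OC(=O)CCCC#CC(=C(Br)Br)CCCCCCCCCCCCCCCc1ccco1 | intermediate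
9 | tert-butyl 7-[bromo(lithio)methylidene]-22-(furan-2-yl)docos-5-ynoate (lithium carbenoid, double-bond geometry not defined) | CC(C)(C)OC(=O)CCCC#CC(=C([Li])Br)CCCCCCCCCCCCCCCc1ccco1 | intermediate
10 | tert-butyl 23-(furan-2-yl)tricosa-5,7-diynoate | CC(C)(C)OC(=O)CCCC#CC#CCCCCCCCCCCCCCCCc1ccco1 | intermediate
11 | trimethylsilyl 23-(furan-2-yl)tricosa-5,7-diynoate | C[Si](C)(C)OC(=O)CCCC#CC#CCCCCCCCCCCCCCCCc1ccco1 | intermediate
12 | 23-(furan-2-yl)tricosa-5,7-diynoic acid | O=C(O)CCCC#CC#CCCCCCCCCCCCCCCCc1ccco1 | target

**Step count**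
Total steps: 5. Longest linear sequence: 5 steps (from furan and 16-bromohexadecanoic acid to the target; 5 enters at step 2).

**Steps most likely to fail, with fallbacks**

Step 4 (carbenoid rearrangement). Risks are butyllithium attack on the ester, protonation of the carbenoid to a vinyl bromide, and C–H insertion. The fallback makes the diyne by sp–sp coupling instead; it sets out from acid chloride 6 (made from 4 as in step 2) together with alkyne 5 and comes back to the route at 10. Compound 6 is reduced with LiAlH(OtBu)3 in THF at −78 °C to 16-(furan-2-yl)hexadecanal F1. Seyferth–Gilbert homologation with dimethyl (1-diazo-2-oxopropyl)phosphonate and K2CO3 in MeOH then gives 2-(heptadec-16-yn-1-yl)furan F2. Separately, 5 is brominated with NBS and catalytic AgNO3 in acetone to tert-butyl 6-bromohex-5-ynoate F3. Cadiot–Chodkiewicz coupling of F2 with F3 (CuCl cat., NH2OH·HCl, n-BuNH2, MeOH/H2O, 0 °C) delivers 10, which goes on to step 5.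

Step 3 (dibromoolefination of an enolisable ynone). Risks are conjugate addition of PPh3 to the ynone and enolisation. The fallback drops the olefination and the organolithium exchange and generates a free alkylidene carbene directly from the ketone; it sets out from 7 and comes back at 10, bypassing 8 and 9. TMSC(Li)N2 (from TMSCHN2 and n-BuLi, THF, −78 °C) adds to the ketone to give the alkoxide tert-butyl 7-[diazo(trimethylsilyl)methyl]-22-(furan-2-yl)-7-(lithiooxy)docos-5-ynoate F4. Peterson elimination gives the diazoalkene tert-butyl 7-(diazomethylidene)-22-(furan-2-yl)docos-5-ynoate F5. Loss of nitrogen on warming to 0 °C gives the alkylidene carbene tert-butyl 22-(furan-2-yl)-7-(λ2-methylidene)docos-5-ynoate F6, whose 1,2-alkynyl shift (Colvin rearrangement) gives 10.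

Step 1 (alkylation of 2-furyllithium by a lithium ω-bromocarboxylate). Risks are elimination, ketone formation at the carboxylate, and a poorly soluble lithium soap. The fallback reverses the polarity and uses furan as the nucleophile in an acylation followed by deoxygenation; it sets out from furan 1 and comes back at 4. Commercial 16-methoxy-16-oxohexadecanoic acid is activated with (CF3CO)2O as 16-methoxy-16-oxohexadecanoic trifluoroacetic anhydride F7. This acylates 1 at C2 (cat. H3PO4, CH2Cl2, rt) to give methyl 16-(furan-2-yl)-16-oxohexadecanoate F8. Wolff–Kishner reduction under Huang-Minlon conditions (N2H4·H2O, KOH, diethylene glycol, 130 → 200 °C) saponifies the ester and passes through 16-(furan-2-yl)-16-hydrazinylidenehexadecanoic acid F9, which loses nitrogen to give 4 after acidification.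

**Further compounds**

F1 | step 4 | 16-(furan-2-yl)hexadecanal | O=CCCCCCCCCCCCCCCCc1ccco1
F2 | step 4 | 2-(heptadec-16-yn-1-yl)furan | C#CCCCCCCCCCCCCCCCc1ccco1
F3 | step 4 | tert-butyl 6-bromohex-5-ynoate | BrC#CCCCC(=O)OC(C)(C)C
F4 | step 3 | tert-butyl 7-[diazo(trimethylsilyl)methyl]-22-(furan-2-yl)-7-(lithiooxy)docos-5-ynoate | CC(C)(C)OC(=O)CCCC#CC(O[Li])(C(=[N+]=[N-])[Si](C)(C)C)CCCCCCCCCCCCCCCc1ccco1
F5 | step 3 | tert-butyl 7-(diazomethylidene)-22-(furan-2-yl)docos-5-ynoate | CC(C)(C)OC(=O)CCCC#CC(=C=[N+]=[N-])CCCCCCCCCCCCCCCc1ccco1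
F6 | step 3 | alkylidene carbene tert-butyl 22-(furan-2-yl)-7-(λ2-methylidene)docos-5-ynoate | CC(C)(C)OC(=O)CCCC#CC(=[C])CCCCCCCCCCCCCCCc1ccco1
F7 | step 1 | 16-methoxy-16-oxohexadecanoic trifluoroacetic anhydride | COC(=O)CCCCCCCCCCCCCCC(=O)OC(=O)C(F)(F)F
F8 | step 1 | methyl 16-(furan-2-yl)-16-oxohexadecanoate | COC(=O)CCCCCCCCCCCCCCC(=O)c1ccco1
F9 | step 1 | 16-(furan-2-yl)-16-hydrazinylidenehexadecanoic acid | OC(=O)CCCCCCCCCCCCCCC(=NN)c1ccco1
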